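**Retrosynthetic overview**
1. The target is opened at the two ketal C–O bonds into all-trans-canthaxanthin (both six-membered rings and the polyene are bought) and a C34 tetramethylsqualene-10,11-diol. The spiro-dioxolane is the only ring made and is closed last.
2. The diol is cut at C9–C10: a chain A C9 magnesium reagent adds under chelation control to an α-hydroxy methyl ketone (C10–C24). C11 comes from the lactone acid of D-glutamic acid and controls C10.
3. That ketone is cut at C13–C14: a light-driven nickel/iridium decarboxylative alkenylation joins the opened lactone to the chain B (E)-alkenyl iodide, whose E olefin comes from alkyne carboalumination.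
4. Chains A and B are cut at C5–C6 and C19–C20: the same light-driven decarboxylative alkenylation joins an outer-unit acid to an inner-unit enol triflate. All four methyl stereocenters are bought in (R)- or (S)-β-citronellene.

Assumption: all-trans-canthaxanthin, both enantiomers of β-citronellene and (2R)-5-oxooxolane-2-carboxylic acid (the lactone acid made from D-glutamic acid) are purchasable; the stereochemical purity of the product is that of these materials.

Locants C1–C24 used in the text count the terpenoid chain from the chain A end.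

Step 1
Reactants: 1 (3R)-3,7-dimethylocta-1,6-diene [(R)-β-citronellene]
Product: 2 (3R)-3,7-dimethyloct-6-en-2-one
Conditions: PdCl2 (10 mol%), CuCl (1 equiv), O2 (1 atm), DMF/H2O 7:1, rt
Reagents that add atoms: water, O
Why: Tsuji–Wacker oxidation: Markovnikov hydroxypalladation occurs only at the monosubstituted vinyl group (O2 is the terminal oxidant), the trisubstituted olefin is inert, and the bought stereocenter, now α to the ketone, is not enolised under these near-neutral conditions.

Step 2
Reactants: 2 (3R)-3,7-dimethyloct-6-en-2-one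
Product: 3 (3R)-2,3,7-trimethylocta-1,6-diene
Conditions: Zn, CH2Br2, TiCl4, THF/CH2Cl2, 0 °C to rt
Reagents that add atoms: dibromomethane, BrCBr
Why: Takai–Lombardo methylenation: the non-basic gem-dizinc/titanium reagent turns C=O into C=CH2 without enolising the α-stereocenter, which a basic Wittig ylide could epimerise.

Step 3
Reactants: 3 (3R)-2,3,7-trimethylocta-1,6-diene
Product: 5 (4R)-4,5-dimethylhex-5-enoic acid, via aldehyde 4 (not isolated)
Conditions: O3 (1.0 equiv, dye end-point), CH2Cl2/MeOH, −78 °C; Me2S; then NaClO2, NaH2PO4, H2O2, MeCN/H2O, 0 °C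
Reagents that add atoms: ozone, [O-][O+]=O; sodium chlorite (NaClO2), [Na+].[O-]Cl=O
Why: Chemoselective ozonolysis (the trisubstituted olefin reacts much faster than the 1,1-disubstituted one, as in the ring-selective cleavage of limonene) followed by Pinnick oxidation with H2O2 as hypochlorite scavenger; the stereocenter is γ to the new carboxyl and untouched.

Step 4
Reactants: 2 (3R)-3,7-dimethyloct-6-en-2-one
Product: 7 (3R)-3,7-dimethylocta-1,6-dien-2-yl trifluoromethanesulfonate, via potassium enolate 6 (not isolated)
Conditions: KN(SiMe3)2, THF, −78 °C; PhNTf2, −78 to 0 °C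
Reagents that add atoms: N-phenylbis(trifluoromethanesulfonimide), O=S(=O)(N(c1ccccc1)S(=O)(=O)C(F)(F)F)C(F)(F)F
Why: Kinetic enolisation and O-triflation: the hindered base removes a methyl proton far faster than the tertiary α-proton, so the terminal enol triflate forms and the stereocenter is kept.

Step 5
Reactants: 8 (3S)-3,7-dimethylocta-1,6-diene [(S)-β-citronellene]
Product: 9 (3S)-3,7-dimethyloct-6-en-2-one
Conditions: PdCl2 (10 mol%), CuCl (1 equiv), O2 (1 atm), DMF/H2O 7:1, rt
Reagents that add atoms: water, O
Why: Tsuji–Wacker oxidation as in step 1, on the enantiomeric diene.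

Step 6
Reactants: 9 (3S)-3,7-dimethyloct-6-en-2-one
Product: 10 (3S)-2,3,7-trimethylocta-1,6-diene
Conditions: Zn, CH2Br2, TiCl4, THF/CH2Cl2, 0 °C to rt
Reagents that add atoms: dibromomethane, BrCBr
Why: Takai–Lombardo methylenation as in step 2, without epimerisation of the α-stereocenter.

Step 7
Reactants: 10 (3S)-2,3,7-trimethylocta-1,6-diene
Product: 12 (4S)-4,5-dimethylhex-5-enoic acid, via aldehyde 11 (not isolated)
Conditions: O3 (1.0 equiv, dye end-point), CH2Cl2/MeOH, −78 °C; Me2S; then NaClO2, NaH2PO4, H2O2, MeCN/H2O, 0 °C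
Reagents that add atoms: ozone, [O-][O+]=O; sodium chlorite (NaClO2), [Na+].[O-]Cl=O
Why: Selective ozonolysis of the trisubstituted olefin and Pinnick oxidation as in step 3.

Step 8
Reactants: 5 (4R)-4,5-dimethylhex-5-enoic acid; 7 (3R)-3,7-dimethylocta-1,6-dien-2-yl trifluoromethanesulfonate
Product: 13 (3R,7R)-2,3,7,11-tetramethyl-6-methylidenedodeca-1,10-diene
Conditions: Ir[dF(CF3)ppy]2(dtbbpy)PF6 (2 mol%), NiCl2·glyme (10 mol%), 4,4'-di-tert-butyl-2,2'-bipyridine (15 mol%), Cs2CO3 (1.5 equiv), Bu4NBr (20 mol%), DMSO, 450 nm LEDs, 25 °C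
Reagents that add atoms: none
Why: Proposed new method: nickel/iridium metallaphotoredox decarboxylative alkenylation extended to an unactivated primary alkanoic acid and an α-branched 1-alkylvinyl triflate; the caesium carboxylate of 5 is oxidised by the photoexcited iridium complex and loses CO2 to give the primary C5 radical, zerovalent nickel inserts into the C–O bond of 7 (bromide additive gives the alkenylnickel bromide), this species captures the radical, the resulting trivalent nickel complex reductively eliminates the C5–C6 bond of the 1,1-disubstituted olefin, and the reduced iridium complex returns nickel to its low-valent state; the closest known reaction is the same dual-catalytic decarboxylative alkenylation of α-heteroatom-substituted and secondary acids with vinyl iodides and bromides; no stereocenter is formed and neither methyl stereocenter is a radical or enolisable site.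

Step 9
Reactants: 12 (4S)-4,5-dimethylhex-5-enoic acid; 7 (3R)-3,7-dimethylocta-1,6-dien-2-yl trifluoromethanesulfonate
Product: 14 (3S,7R)-2,3,7,11-tetramethyl-6-methylidenedodeca-1,10-diene
Conditions: Ir[dF(CF3)ppy]2(dtbbpy)PF6 (2 mol%), NiCl2·glyme (10 mol%), 4,4'-di-tert-butyl-2,2'-bipyridine (15 mol%), Cs2CO3 (1.5 equiv), Bu4NBr (20 mol%), DMSO, 450 nm LEDs, 25 °C
Reagents that add atoms: none
Why: Proposed new method: the same metallaphotoredox decarboxylative alkenylation as in step 8 (carboxylate oxidation and loss of CO2, capture of the primary radical by the alkenylnickel species from the enol triflate, reductive elimination from trivalent nickel; closest known reaction: decarboxylative alkenylation of activated acids with vinyl halides), here forming the C19–C20 bond of chain B from the enantiomeric acid.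

Step 10
Reactants: 13 (3R,7R)-2,3,7,11-tetramethyl-6-methylidenedodeca-1,10-diene
Product: 16 (4R,8R)-4,8,9-trimethyl-5-methylidenedec-9-enoic acid, via aldehyde 15 (not isolated)
Conditions: O3 (1.0 equiv, dye end-point), CH2Cl2/MeOH, −78 °C; Me2S; then NaClO2, NaH2PO4, H2O2, MeCN/H2O, 0 °C
Reagents that add atoms: ozone, [O-][O+]=O; sodium chlorite (NaClO2), [Na+].[O-]Cl=O
Why: Selective ozonolysis of the single trisubstituted olefin in the presence of two less electron-rich 1,1-disubstituted olefins, then Pinnick oxidation; the carboxyl carbon is the one later excised.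

Step 11
Reactants: 16 (4R,8R)-4,8,9-trimethyl-5-methylidenedec-9-enoic acid
Product: 18 (3R,7R)-9-iodo-2,3,7-trimethyl-6-methylidenenon-1-ene, via thiohydroxamate ester 17 (not isolated)
Conditions: N-hydroxypyridine-2-thione, DCC, DMAP (cat.), CH2Cl2, 0 °C to rt, dark; then CHI3, hν (tungsten lamp), rt
Reagents that add atoms: iodoform, IC(I)I
Why: Barton decarboxylative iodination: photolysis of the thiohydroxamate ester gives the primary C9 radical, which takes iodine from iodoform in a radical chain faster than it can shift hydrogen; a pent-4-enyl radical does not cyclise and the olefins are inert.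

Step 12
Reactants: 14 (3S,7R)-2,3,7,11-tetramethyl-6-methylidenedodeca-1,10-diene
Product: 19 (4R,8S)-4,8,9-trimethyl-5-methylidenedec-9-enal
Conditions: O3 (1.0 equiv, dye end-point), CH2Cl2/MeOH, −78 °C; Me2S
Reagents that add atoms: ozone, [O-][O+]=O
Why: Selective reductive ozonolysis of the trisubstituted olefin as in step 10, stopped at the aldehyde.

Step 13
Reactants: 19 (4R,8S)-4,8,9-trimethyl-5-methylidenedec-9-enal
Product: 20 (5R,9S)-5,9,10-trimethyl-6-methylideneundec-10-en-1-yne
Conditions: dimethyl (1-diazo-2-oxopropyl)phosphonate, K2CO3, MeOH, 0 °C to rt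
Reagents that add atoms: dimethyl (1-diazo-2-oxopropyl)phosphonate, COP(=O)(OC)C(=[N+]=[N-])C(C)=O
Why: Ohira–Bestmann homologation of the aldehyde to the terminal alkyne under mild carbonate conditions; the nearest stereocenter is γ to the carbonyl and cannot epimerise.

Step 14
Reactants: 20 (5R,9S)-5,9,10-trimethyl-6-methylideneundec-10-en-1-yne
Product: 22 (1E,5R,9S)-1-iodo-2,5,9,10-tetramethyl-6-methylideneundeca-1,10-diene, via alkenylalane 21 (not isolated)
Conditions: AlMe3 (2.5 equiv), Cp2ZrCl2 (25 mol%), CH2Cl2, 0 °C to rt; then I2, THF, −30 °C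
Reagents that add atoms: trimethylaluminium (AlMe3), C[Al](C)C; iodine, I[I]
Why: Negishi zirconium-catalysed carboalumination: methyl and aluminium add syn across the terminal alkyne with methyl on the internal carbon, and iodinolysis with retention gives only the (E)-alkenyl iodide (the future C14=C15 geometry); 1,1-disubstituted olefins do not react.

Step 15
Reactants: 23 (2R)-5-oxooxolane-2-carboxylic acid
Product: 24 (2R)-N-methoxy-N-methyl-5-oxooxolane-2-carboxamide
Conditions: MeNH(OMe)·HCl, EDC·HCl, N-methylmorpholine, CH2Cl2, 0 °C to rt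
Reagents that add atoms: N,O-dimethylhydroxylamine hydrochloride, CNOC.Cl
Why: Carbodiimide amidation to the Weinreb amide; it masks the α-oxy carboxyl (future C10) so that only the lactone carboxyl can later be decarboxylated, and the lactone and the bought stereocenter (future C11) are untouched.

Step 16
Reactants: 24 (2R)-N-methoxy-N-methyl-5-oxooxolane-2-carboxamide; 22 (1E,5R,9S)-1-iodo-2,5,9,10-tetramethyl-6-methylideneundeca-1,10-diene
Product: 26 (2R,5E,9R,13S)-2-hydroxy-N-methoxy-N,6,9,13,14-pentamethyl-10-methylidenepentadeca-5,14-dienamide, via caesium hydroxy carboxylate 25 (not isolated)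
Conditions: CsOH·H2O (1.0 equiv), THF/H2O, 0 °C, solvent removed; then 22, Ir[dF(CF3)ppy]2(dtbbpy)PF6 (2 mol%), NiCl2·glyme (10 mol%), 4,4'-di-tert-butyl-2,2'-bipyridine (15 mol%), DMSO, 450 nm LEDs, 25 °C
Reagents that add atoms: none
Why: Proposed new method: the lactone serves as a masked primary carboxylate; hydroxide opening gives the caesium γ-hydroxy carboxylate, the photoexcited iridium complex oxidises it, loss of CO2 gives the primary C13 radical, the alkenylnickel species formed from zerovalent nickel and iodide 22 captures it, and reductive elimination from trivalent nickel forms C13–C14 with retention of the E geometry, the free hydroxyl and the Weinreb amide being spectators and C11 not a radical site; closest known reaction: nickel/iridium decarboxylative alkenylation of α-oxy, α-amino and secondary acids with vinyl iodides.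

Step 17
Reactants: 26 (2R,5E,9R,13S)-2-hydroxy-N-methoxy-N,6,9,13,14-pentamethyl-10-methylidenepentadeca-5,14-dienamide
Product: 27 (3R,6E,10R,14S)-3-hydroxy-7,10,14,15-tetramethyl-11-methylidenehexadeca-6,15-dien-2-one
Conditions: MeMgBr (3 equiv), THF, −78 to 0 °C; aq. NH4Cl
Reagents that add atoms: methylmagnesium bromide (MeMgBr), C[Mg]Br
Why: Weinreb ketone synthesis: the first equivalent deprotonates the hydroxyl, the second adds once, and the magnesium-chelated tetrahedral adduct survives until work-up, so no over-addition occurs and the α-stereocenter is kept.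

Step 18
Reactants: 18 (3R,7R)-9-iodo-2,3,7-trimethyl-6-methylidenenon-1-ene; 27 (3R,6E,10R,14S)-3-hydroxy-7,10,14,15-tetramethyl-11-methylidenehexadeca-6,15-dien-2-one
Product: 31 (3R,7R,10R,11R,14E,18R,22S)-2,3,7,10,15,18,22,23-octamethyl-6,19-dimethylidenetetracosa-1,14,23-triene-10,11-diol, via alkyllithium 28 (not isolated), via alkylmagnesium bromide 29 (not isolated), via chloromagnesium alkoxide 30 (not isolated)
Conditions: 18: t-BuLi (2.1 equiv), Et2O/pentane, −78 °C, then MgBr2·OEt2; 27: t-BuMgCl (1.0 equiv), THF, −78 °C; combined (1.5 equiv of the magnesium reagent), −78 to −20 °C; aq. NH4Cl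
Reagents that add atoms: none
Why: Cram-chelate-controlled Grignard addition: magnesium bridges the C11 alkoxide and the C10 carbonyl in a five-membered chelate and the chain A nucleophile attacks the face bearing the C11 hydrogen, anti to the C12 chain, which with methyl already on the ketone gives the (10R,11R) diol; lithium–iodine exchange and transmetalation to magnesium are standard.

Step 19
Reactants: 31 (3R,7R,10R,11R,14E,18R,22S)-2,3,7,10,15,18,22,23-octamethyl-6,19-dimethylidenetetracosa-1,14,23-triene-10,11-diol; 32 all-trans-canthaxanthin (β,β-carotene-4,4'-dione)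
Product: 33 the target: canthaxanthin mono-spiroketal with diol 31 and (R)-configured spiro carbon
Conditions: 32 (3 equiv), i-PrOSiMe3 (3 equiv), Me3SiOTf (10 mol%), 2,6-di-tert-butylpyridine (10 mol%), CH2Cl2, −40 °C, dark, argon; pyridine quench; chromatography, then HPLC
Reagents that add atoms: none
Why: Noyori-type silyl-mediated ketalisation under aprotic conditions (no free acid on the polyene, and the tetrasubstituted enone cannot deconjugate): the secondary C11 oxygen adds first, the oxocarbenium ion holds C11 on the ring-CH2 side away from the C5 methyl, and the tertiary C10 oxygen closes through the rotamer that turns the C12 chain away from the ring, which is predicted to give the (R)-spiro carbon; the ratio is not known in advance, so any spiro epimer is removed by HPLC and re-equilibrated, and excess 32 suppresses the bis-ketal and is recovered.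

**Compound list**
1 | (3R)-3,7-dimethylocta-1,6-diene, (R)-β-citronellene | C=C[C@H](C)CCC=C(C)C | starting material
2 | (3R)-3,7-dimethyloct-6-en-2-one | CC(=O)[C@H](C)CCC=C(C)C | intermediate
3 | (3R)-2,3,7-trimethylocta-1,6-diene | C=C(C)[C@H](C)CCC=C(C)C | intermediate
4 | (4R)-4,5-dimethylhex-5-enal | C=C(C)[C@H](C)CCC=O | intermediate
5 | (4R)-4,5-dimethylhex-5-enoic acid | C=C(C)[C@H](C)CCC(=O)O | intermediate
6 | potassium (3R)-3,7-dimethylocta-1,6-dien-2-olate | [K+].[O-]C(=C)[C@H](C)CCC=C(C)C | intermediate
7 | (3R)-3,7-dimethylocta-1,6-dien-2-yl trifluoromethanesulfonate | C=C(OS(=O)(=O)C(F)(F)F)[C@H](C)CCC=C(C)C | intermediate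
8 | (3S)-3,7-dimethylocta-1,6-diene, (S)-β-citronellene | C=C[C@@H](C)CCC=C(C)C | starting material
9 | (3S)-3,7-dimethyloct-6-en-2-one | CC(=O)[C@@H](C)CCC=C(C)C | intermediate
10 | (3S)-2,3,7-trimethylocta-1,6-diene | C=C(C)[C@@H](C)CCC=C(C)C | intermediate
11 | (4S)-4,5-dimethylhex-5-enal | C=C(C)[C@@H](C)CCC=O | intermediate
12 | (4S)-4,5-dimethylhex-5-enoic acid | C=C(C)[C@@H](C)CCC(=O)O | intermediate
13 | (3R,7R)-2,3,7,11-tetramethyl-6-methylidenedodeca-1,10-diene | C=C(C)[C@H](C)CCC(=C)[C@H](C)CCC=C(C)C | intermediate
14 | (3S,7R)-2,3,7,11-tetramethyl-6-methylidenedodeca-1,10-diene | C=C(C)[C@@H](C)CCC(=C)[C@H](C)CCC=C(C)C | intermediate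
15 | (4R,8R)-4,8,9-trimethyl-5-methylidenedec-9-enal | C=C(C)[C@H](C)CCC(=C)[C@H](C)CCC=O | intermediate
16 | (4R,8R)-4,8,9-trimethyl-5-methylidenedec-9-enoic acid | C=C(C)[C@H](C)CCC(=C)[C@H](C)CCC(=O)O | intermediate
17 | 2-sulfanylidenepyridin-1(2H)-yl (4R,8R)-4,8,9-trimethyl-5-methylidenedec-9-enoate | C=C(C)[C@H](C)CCC(=C)[C@H](C)CCC(=O)ON1C=CC=CC1=S | intermediate
18 | (3R,7R)-9-iodo-2,3,7-trimethyl-6-methylidenenon-1-ene | C=C(C)[C@H](C)CCC(=C)[C@H](C)CCI | intermediate
19 | (4R,8S)-4,8,9-trimethyl-5-methylidenedec-9-enal | C=C(C)[C@@H](C)CCC(=C)[C@H](C)CCC=O | intermediate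
20 | (5R,9S)-5,9,10-trimethyl-6-methylideneundec-10-en-1-yne | C=C(C)[C@@H](C)CCC(=C)[C@H](C)CCC#C | intermediate
21 | dimethyl[(1E,5R,9S)-2,5,9,10-tetramethyl-6-methylideneundeca-1,10-dien-1-yl]alane | C=C(C)[C@@H](C)CCC(=C)[C@H](C)CC/C(C)=C/[Al](C)C | intermediate
22 | (1E,5R,9S)-1-iodo-2,5,9,10-tetramethyl-6-methylideneundeca-1,10-diene | C=C(C)[C@@H](C)CCC(=C)[C@H](C)CC/C(C)=C/I | intermediate
23 | (2R)-5-oxooxolane-2-carboxylic acid | OC(=O)[C@H]1CCC(=O)O1 | starting material
24 | (2R)-N-methoxy-N-methyl-5-oxooxolane-2-carboxamide | CON(C)C(=O)[C@H]1CCC(=O)O1 | intermediate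
25 | caesium (4R)-4-hydroxy-5-[methoxy(methyl)amino]-5-oxopentanoate | [Cs+].[O-]C(=O)CC[C@@H](O)C(=O)N(C)OC | intermediate
26 | (2R,5E,9R,13S)-2-hydroxy-N-methoxy-N,6,9,13,14-pentamethyl-10-methylidenepentadeca-5,14-dienamide | C=C(C)[C@@H](C)CCC(=C)[C@H](C)CC/C(C)=C/CC[C@@H](O)C(=O)N(C)OC | intermediate
27 | (3R,6E,10R,14S)-3-hydroxy-7,10,14,15-tetramethyl-11-methylidenehexadeca-6,15-dien-2-one | C=C(C)[C@@H](C)CCC(=C)[C@H](C)CC/C(C)=C/CC[C@@H](O)C(C)=O | intermediate
28 | [(3R,7R)-3,7,8-trimethyl-4-methylidenenon-8-en-1-yl]lithium | C=C(C)[C@H](C)CCC(=C)[C@H](C)CC[Li] | intermediate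
29 | bromo[(3R,7R)-3,7,8-trimethyl-4-methylidenenon-8-en-1-yl]magnesium | C=C(C)[C@H](C)CCC(=C)[C@H](C)CC[Mg]Br | intermediate
30 | chloromagnesium alkoxide of 27 | C=C(C)[C@@H](C)CCC(=C)[C@H](C)CC/C(C)=C/CC[C@@H](O[Mg]Cl)C(C)=O | intermediate
31 | (3R,7R,10R,11R,14E,18R,22S)-2,3,7,10,15,18,22,23-octamethyl-6,19-dimethylidenetetracosa-1,14,23-triene-10,11-diol (locants from the chain A end) | C=C(C)[C@H](C)CCC(=C)[C@H](C)CC[C@@](C)(O)[C@H](O)CC/C=C(\C)CC[C@@H](C)C(=C)CC[C@H](C)C(=C)C | intermediate
32 | all-trans-canthaxanthin, β,β-carotene-4,4'-dione | O=C1CCC(C)(C)C(/C=C/C(C)=C/C=C/C(C)=C/C=C/C=C(C)/C=C/C=C(C)/C=C/C2=C(C)C(=O)CCC2(C)C)=C1C | starting material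
33 | CNP0354203.2: canthaxanthin mono-ketal in which one ring carbonyl carbon is the (R)-spiro carbon of a 1,3-dioxolane built on O10 and O11 of diol 31 | C=C(C)[C@H](C)CCC(=C)[C@H](C)CC[C@@]1(C)O[C@@]2(CCC(C)(C)C(/C=C/C(C)=C/C=C/C(C)=C/C=C/C=C(C)/C=C/C=C(C)/C=C/C3=C(C)C(=O)CCC3(C)C)=C2C)O[C@@H]1CC/C=C(\C)CC[C@@H](C)C(=C)CC[C@H](C)C(=C)C | target

**Step count**
Total: 19 steps. Longest linear sequence: 11 steps (8 → 9 → 10 → 12 → 14 → 19 → 20 → 22 → 26 → 27 → 31 → 33; steps 5, 6, 7, 9, 12, 13, 14, 16, 17, 18, 19).

**The three steps most likely to fail**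

Step 8 (proposed new method; step 9 is the same reaction and shares the risk). Primary carboxylates are oxidised and decarboxylated more slowly than the activated acids for which this coupling is established. The alkenylnickel species may instead form the enol ester by C–O coupling. The C5 radical can also shift a hydrogen from the allylic methyl group before nickel captures it. The fallback uses known two-electron chemistry; it sets out from acid 5 (triflate 7 is used as made) and comes back at 13. Acid 5 is converted with N-hydroxypyridine-2-thione and DCC into the thiohydroxamate ester F1 and photolysed with iodoform, as in step 11, to (3R)-5-iodo-2,3-dimethylpent-1-ene F2. Zinc dust with LiCl in THF gives [(3R)-3,4-dimethylpent-4-en-1-yl]zinc iodide F3, and a Pd(PPh3)4-catalysed Negishi coupling of F3 with 7 gives 13.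

Step 16 (the same new method on a lactone-derived γ-hydroxy carboxylate). Here the primary carboxylate carries a free hydroxyl and an α-hydroxy amide, so slow decarboxylation, relactonisation on any acidification and O-alkenylation are all possible. The fallback uses the known thermal nickel-catalysed decarboxylative alkenylation of a redox-active ester with an alkenylzinc; it sets out from salt 25 and iodide 22 and comes back at 26. Salt 25 is O-silylated (t-BuMe2SiCl, imidazole, then aqueous K2CO3 to cleave the silyl ester) to (4R)-4-[(tert-butyldimethylsilyl)oxy]-5-[methoxy(methyl)amino]-5-oxopentanoic acid F4 and esterified with N-hydroxyphthalimide and DIC to the redox-active ester F5. Iodide 22 is converted by t-BuLi into the alkenyllithium F6 and by ZnCl2 into the alkenylzinc chloride F7. Coupling of F5 with F7 (NiCl2·glyme, 2,2'-bipyridine, THF/DMF) gives the silyl ether F8, and Bu4NF releases 26.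

Step 19. The carbonyl is deactivated by conjugation with the polyene, the diol is a hindered secondary/tertiary pair, the polyene does not tolerate free acid, and bis-ketal and the spiro epimer can form. The fallback replaces the direct silyl-mediated condensation by a ketal exchange; it sets out from 32 and comes back at 33. Canthaxanthin 32 is first converted with HC(OMe)3/MeOH and pyridinium p-toluenesulfonate into canthaxanthin mono(dimethyl ketal) F9, separated from 32 and bis-ketal. F9 is then exchanged with diol 31 under the same mild catalyst in benzene over 4 Å sieves, which take up the methanol, to give 33.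

**Further compounds**
F1 | step 8 | 2-sulfanylidenepyridin-1(2H)-yl (4R)-4,5-dimethylhex-5-enoate | C=C(C)[C@H](C)CCC(=O)ON1C=CC=CC1=S
F2 | step 8 | (3R)-5-iodo-2,3-dimethylpent-1-ene | C=C(C)[C@H](C)CCI
F3 | step 8 | [(3R)-3,4-dimethylpent-4-en-1-yl]zinc iodide | C=C(C)[C@H](C)CC[Zn]I
F4 | step 16 | (4R)-4-[(tert-butyldimethylsilyl)oxy]-5-[methoxy(methyl)amino]-5-oxopentanoic acid | OC(=O)CC[C@@H](O[Si](C)(C)C(C)(C)C)C(=O)N(C)OC
F5 | step 16 | 1,3-dioxoisoindolin-2-yl (4R)-4-[(tert-butyldimethylsilyl)oxy]-5-[methoxy(methyl)amino]-5-oxopentanoate | O=C(CC[C@@H](O[Si](C)(C)C(C)(C)C)C(=O)N(C)OC)ON1C(=O)c2ccccc2C1=O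
F6 | step 16 | [(1E,5R,9S)-2,5,9,10-tetramethyl-6-methylideneundeca-1,10-dien-1-yl]lithium | C=C(C)[C@@H](C)CCC(=C)[C@H](C)CC/C(C)=C/[Li]
F7 | step 16 | chloro[(1E,5R,9S)-2,5,9,10-tetramethyl-6-methylideneundeca-1,10-dien-1-yl]zinc | C=C(C)[C@@H](C)CCC(=C)[C@H](C)CC/C(C)=C/[Zn]Cl
F8 | step 16 | (2R,5E,9R,13S)-2-[(tert-butyldimethylsilyl)oxy]-N-methoxy-N,6,9,13,14-pentamethyl-10-methylidenepentadeca-5,14-dienamide | C=C(C)[C@@H](C)CCC(=C)[C@H](C)CC/C(C)=C/CC[C@@H](O[Si](C)(C)C(C)(C)C)C(=O)N(C)OC
F9 | step 19 | 4,4-dimethoxy-β,β-caroten-4'-one, canthaxanthin mono(dimethyl ketal) | COC1(OC)CCC(C)(C)C(/C=C/C(C)=C/C=C/C(C)=C/C=C/C=C(C)/C=C/C=C(C)/C=C/C2=C(C)C(=O)CCC2(C)C)=C1C
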